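**Retrosynthetic overview**

1. Target 18 comes from tert-butyl ester 17 by acidolysis; 17 comes from Steglich esterification of hydroxy enal 12 with dienoic acid 16 (made from (R)-2-methylbutan-1-ol by oxidation/Wittig, then Horner–Wadsworth–Emmons).
2. 12 comes from bicyclic enone 8 by C1 alkylation with a 2-(chloromethyl)allyl unit (later oxidised to the enal) and gamma-hydroxylation at C4 through the silyl dienol ether.
3. 8 comes from keto ester 5 by propargylation at C2 (quaternary centre), alkyne hydration and intramolecular aldol condensation.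
4. 5 comes from enone acid 3 by asymmetric hydrogenation; 3 comes from 3-methoxy-2-methylbenzoic acid 1 by Birch reduction and hydrolysis, so the arene supplies the whole six-membered ring with the C7 carboxyl, C7a methyl and C3a carbonyl in place.
5. Ring order: six-membered ring first (from the benzene ring), five-membered ring second (aldol).

Assumption: (R)-2-methylbutan-1-ol is taken as a catalogue compound; all configurations follow the given SMILES, whose side-chain centre is R.

**Route**

Step 1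
Reactants: 1 3-methoxy-2-methylbenzoic acid
Product: 3 2-methyl-3-oxocyclohex-1-ene-1-carboxylic acid, via 1,4-dihydro enol ether acid 2 (not isolated)
Conditions: Li, NH3(l), THF, tBuOH, −78 °C; NH4Cl; then 2 M HCl, THF, 60 °C
Reagents that add atoms: water, O
Why: Birch reduction of the benzoate protonates C1 and C4 to give the 1,4-dihydro enol ether, and aqueous acid hydrolyses the enol ether and moves the remaining C=C into conjugation with both carbonyl groups, so the arene delivers the future C7 carboxyl, C7a methyl and C3a carbonyl in one operation with no stereocentre formed yet.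

Step 2
Reactants: 3 2-methyl-3-oxocyclohex-1-ene-1-carboxylic acid
Product: 4 (1R,2R)-2-methyl-3-oxocyclohexane-1-carboxylic acid
Conditions: H2 (50 bar), Ru(OAc)2[(R)-BINAP] (1 mol %), MeOH, 40 °C
Reagents that add atoms: none
Why: Carboxylate-directed Noyori-type asymmetric hydrogenation of the tetrasubstituted acrylic acid adds H2 syn to one enantioface, which sets C1 as R (C2 is formed cis and is erased in step 4), the BINAP antipode being fixed by one screening run.

Step 3
Reactants: 4 (1R,2R)-2-methyl-3-oxocyclohexane-1-carboxylic acid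
Product: 5 tert-butyl (1R,2R)-2-methyl-3-oxocyclohexane-1-carboxylate
Conditions: Cl3CC(=NH)OtBu, BF3·OEt2 (cat.), CH2Cl2/cyclohexane, 23 °C
Reagents that add atoms: tert-butyl 2,2,2-trichloroacetimidate, CC(C)(C)OC(=N)C(Cl)(Cl)Cl
Why: Acid-catalysed O-alkylation of the carboxylic acid by the trichloroacetimidate (imidate esterification) never activates the acyl carbon, so C1 keeps its configuration.

Step 4
Reactants: 5 tert-butyl (1R,2R)-2-methyl-3-oxocyclohexane-1-carboxylate
Product: 6 tert-butyl (1R,2S)-2-methyl-3-oxo-2-(prop-2-yn-1-yl)cyclohexane-1-carboxylate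
Conditions: KH (0.95 equiv), THF, 23 °C; then HC≡CCH2Br, −20 → 0 °C
Reagents that add atoms: propargyl bromide (3-bromoprop-1-yne), C#CCBr
Why: Equilibration with a slight deficit of base gives the more substituted (thermodynamic) potassium enolate, whose C-alkylation (enolate alkylation) occurs anti to the adjacent pseudoaxial ester and so sets the quaternary C2 as S with methyl cis to the ester.

Step 5
Reactants: 6 tert-butyl (1R,2S)-2-methyl-3-oxo-2-(prop-2-yn-1-yl)cyclohexane-1-carboxylate
Product: 8 tert-butyl (7R,7aS)-7a-methyl-2-oxo-2,4,5,6,7,7a-hexahydro-1H-indene-7-carboxylate, via 1,4-diketone 7 (not isolated)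
Conditions: Ph3PAuNTf2 (2 mol %), H2O, 1,4-dioxane, 60 °C; then KOH, MeOH, 60 °C
Reagents that add atoms: water, O
Why: Carbonyl-assisted Markovnikov hydration of the terminal alkyne (gold-catalysed alkyne hydration) gives the 1,4-diketone, whose methyl ketone enolate closes onto the ring ketone by intramolecular aldol condensation to the cyclopentenone, leaving both stereocentres untouched.

Step 6
Reactants: 8 tert-butyl (7R,7aS)-7a-methyl-2-oxo-2,4,5,6,7,7a-hexahydro-1H-indene-7-carboxylate
Product: 9 tert-butyl (1R,7R,7aS)-1-[2-(chloromethyl)prop-2-en-1-yl]-7a-methyl-2-oxo-2,4,5,6,7,7a-hexahydro-1H-indene-7-carboxylate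
Conditions: LiN(iPr)2, THF, −78 °C; then CH2=C(CH2Cl)2 (4 equiv), DMPU, −78 → −10 °C
Reagents that add atoms: 3-chloro-2-(chloromethyl)prop-1-ene, C=C(CCl)CCl
Why: Kinetic deprotonation gives the cross-conjugated lithium enolate at C1, which is alkylated (enolate alkylation) on the face of the small angular methyl and anti to the C7 branch that carries the bulky tert-butyl ester, setting C1 as R, the epimer that is also expected to be the more stable one at this enolisable centre.

Step 7
Reactants: 9 tert-butyl (1R,7R,7aS)-1-[2-(chloromethyl)prop-2-en-1-yl]-7a-methyl-2-oxo-2,4,5,6,7,7a-hexahydro-1H-indene-7-carboxylate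
Product: 11 tert-butyl (1R,4S,7R,7aS)-1-[2-(chloromethyl)prop-2-en-1-yl]-4-hydroxy-7a-methyl-2-oxo-2,4,5,6,7,7a-hexahydro-1H-indene-7-carboxylate, via trimethylsilyl dienol ether 10 (not isolated)
Conditions: Me3SiOTf, iPr2NEt, CH2Cl2, 0 °C; then mCPBA, NaHCO3, CH2Cl2, −20 °C; then aq. citric acid
Reagents that add atoms: 3-chloroperbenzoic acid (mCPBA), O=C(OO)c1cccc(Cl)c1; trimethylsilyl trifluoromethanesulfonate, C[Si](C)(C)OS(=O)(=O)C(F)(F)F (its silyl group stays only in 10)
Why: Soft enolisation through the unhindered gamma-hydrogens gives the extended silyl dienol ether, and the peracid attacks its gamma terminus axially, syn to the angular methyl as in the 6β-hydroxylation of steroidal 3,5-dienol ethers (vinylogous Rubottom oxidation), which sets C4 as S.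

Step 8
Reactants: 11 tert-butyl (1R,4S,7R,7aS)-1-[2-(chloromethyl)prop-2-en-1-yl]-4-hydroxy-7a-methyl-2-oxo-2,4,5,6,7,7a-hexahydro-1H-indene-7-carboxylate
Product: 12 tert-butyl (1R,4S,7R,7aS)-1-(2-formylprop-2-en-1-yl)-4-hydroxy-7a-methyl-2-oxo-2,4,5,6,7,7a-hexahydro-1H-indene-7-carboxylate
Conditions: N-methylmorpholine N-oxide (4 equiv), NaI (0.2 equiv), MeCN, 45 °C
Reagents that add atoms: N-methylmorpholine N-oxide, C[N+]1([O-])CCOCC1
Why: Kornblum-type oxidation, in which the amine N-oxide displaces the iodide-activated allylic chloride and the N–O bond then breaks with loss of the amine, gives the 2-substituted acrolein without touching the alcohol or the stereocentres.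

Step 9
Reactants: 13 (R)-2-methylbutan-1-ol
Product: 15 (2E,4R)-2,4-dimethylhex-2-enal, via (R)-2-methylbutanal 14 (not isolated)
Conditions: TEMPO (cat.), KBr (cat.), NaOCl, NaHCO3, CH2Cl2/H2O, 0 °C; organic phase dried; then Ph3P=C(CH3)CHO, CH2Cl2, 40 °C
Reagents that add atoms: 2-(triphenylphosphoranylidene)propanal, CC(C=O)=P(c1ccccc1)(c1ccccc1)c1ccccc1
Why: Anelli oxidation (TEMPO/NaOCl) gives the configurationally labile aldehyde under buffered conditions and the stabilised ylide traps it at once in an E-selective Wittig reaction, so the stereocentre comes unchanged from the chiral pool.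

Step 10
Reactants: 15 (2E,4R)-2,4-dimethylhex-2-enal
Product: 16 (2E,4E,6R)-4,6-dimethylocta-2,4-dienoic acid
Conditions: (EtO)2P(O)CH2CO2H, nBuLi (2 equiv), THF, −78 → 0 °C; then aq. HCl
Reagents that add atoms: diethylphosphonoacetic acid, OC(=O)CP(=O)(OCC)OCC
Why: Horner–Wadsworth–Emmons olefination with the dianion of the phosphonoacetic acid gives the 2E acid directly without an ester hydrolysis step and leaves the 4E bond and C6 untouched.

Step 11
Reactants: 12 tert-butyl (1R,4S,7R,7aS)-1-(2-formylprop-2-en-1-yl)-4-hydroxy-7a-methyl-2-oxo-2,4,5,6,7,7a-hexahydro-1H-indene-7-carboxylate; 16 (2E,4E,6R)-4,6-dimethylocta-2,4-dienoic acid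
Product: 17 tert-butyl (1R,4S,7R,7aS)-4-{[(2E,4E,6R)-4,6-dimethylocta-2,4-dienoyl]oxy}-1-(2-formylprop-2-en-1-yl)-7a-methyl-2-oxo-2,4,5,6,7,7a-hexahydro-1H-indene-7-carboxylate
Conditions: N,N'-diisopropylcarbodiimide, DMAP (0.2 equiv), CH2Cl2, 0 → 23 °C
Reagents that add atoms: none
Why: Steglich esterification (carbodiimide activation, DMAP acyl transfer) acylates the axial allylic alcohol with retention at C4 because its C–O bond is not broken.

Step 12
Reactants: 17 tert-butyl (1R,4S,7R,7aS)-4-{[(2E,4E,6R)-4,6-dimethylocta-2,4-dienoyl]oxy}-1-(2-formylprop-2-en-1-yl)-7a-methyl-2-oxo-2,4,5,6,7,7a-hexahydro-1H-indene-7-carboxylate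
Product: 18 (1R,4S,7R,7aS)-4-{[(2E,4E,6R)-4,6-dimethylocta-2,4-dienoyl]oxy}-1-(2-formylprop-2-en-1-yl)-7a-methyl-2-oxo-2,4,5,6,7,7a-hexahydro-1H-indene-7-carboxylic acid
Conditions: CF3CO2H/CH2Cl2 (1:4), 0 °C
Reagents that add atoms: none
Why: Acidolysis of the tert-butyl ester by loss of 2-methylpropene (E1) frees the acid under anhydrous conditions that leave the dienoate, enal, enone and all stereocentres unchanged.

**Compound list**

1 | 3-methoxy-2-methylbenzoic acid | COc1cccc(C(=O)O)c1C | starting material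
2 | 3-methoxy-2-methylcyclohexa-2,5-diene-1-carboxylic acid (racemic) | COC1=C(C)C(C(=O)O)C=CC1 | intermediate (not isolated)
3 | 2-methyl-3-oxocyclohex-1-ene-1-carboxylic acid | CC1=C(C(=O)O)CCCC1=O | intermediate
4 | (1R,2R)-2-methyl-3-oxocyclohexane-1-carboxylic acid | O=C1CCC[C@@H](C(=O)O)[C@H]1C | intermediate
5 | tert-butyl (1R,2R)-2-methyl-3-oxocyclohexane-1-carboxylate | O=C1CCC[C@@H](C(=O)OC(C)(C)C)[C@H]1C | intermediate
6 | tert-butyl (1R,2S)-2-methyl-3-oxo-2-(prop-2-yn-1-yl)cyclohexane-1-carboxylate | O=C1CCC[C@@H](C(=O)OC(C)(C)C)[C@@]1(CC#C)C | intermediate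
7 | tert-butyl (1R,2S)-2-methyl-3-oxo-2-(2-oxopropyl)cyclohexane-1-carboxylate | O=C1CCC[C@@H](C(=O)OC(C)(C)C)[C@@]1(CC(C)=O)C | intermediate (not isolated)
8 | tert-butyl (7R,7aS)-7a-methyl-2-oxo-2,4,5,6,7,7a-hexahydro-1H-indene-7-carboxylate | C1C(=O)C=C2CCC[C@@H](C(=O)OC(C)(C)C)[C@@]21C | intermediate
9 | tert-butyl (1R,7R,7aS)-1-[2-(chloromethyl)prop-2-en-1-yl]-7a-methyl-2-oxo-2,4,5,6,7,7a-hexahydro-1H-indene-7-carboxylate | C=C(CCl)C[C@H]1C(=O)C=C2CCC[C@@H](C(=O)OC(C)(C)C)[C@@]21C | intermediate
10 | tert-butyl (1R,7R,7aS)-1-[2-(chloromethyl)prop-2-en-1-yl]-7a-methyl-2-[(trimethylsilyl)oxy]-5,6,7,7a-tetrahydro-1H-indene-7-carboxylate | C=C(CCl)C[C@H]1C(O[Si](C)(C)C)=CC2=CCC[C@@H](C(=O)OC(C)(C)C)[C@@]21C | intermediate (not isolated)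
11 | tert-butyl (1R,4S,7R,7aS)-1-[2-(chloromethyl)prop-2-en-1-yl]-4-hydroxy-7a-methyl-2-oxo-2,4,5,6,7,7a-hexahydro-1H-indene-7-carboxylate | C=C(CCl)C[C@H]1C(=O)C=C2[C@@H](O)CC[C@@H](C(=O)OC(C)(C)C)[C@@]21C | intermediate
12 | tert-butyl (1R,4S,7R,7aS)-1-(2-formylprop-2-en-1-yl)-4-hydroxy-7a-methyl-2-oxo-2,4,5,6,7,7a-hexahydro-1H-indene-7-carboxylate | C=C(C=O)C[C@H]1C(=O)C=C2[C@@H](O)CC[C@@H](C(=O)OC(C)(C)C)[C@@]21C | intermediate
13 | (R)-2-methylbutan-1-ol | OC[C@H](C)CC | starting material
14 | (R)-2-methylbutanal | O=C[C@H](C)CC | intermediate (not isolated)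
15 | (2E,4R)-2,4-dimethylhex-2-enal | O=C/C(C)=C/[C@H](C)CC | intermediate
16 | (2E,4E,6R)-4,6-dimethylocta-2,4-dienoic acid | OC(=O)/C=C/C(C)=C/[C@H](C)CC | intermediate
17 | tert-butyl (1R,4S,7R,7aS)-4-{[(2E,4E,6R)-4,6-dimethylocta-2,4-dienoyl]oxy}-1-(2-formylprop-2-en-1-yl)-7a-methyl-2-oxo-2,4,5,6,7,7a-hexahydro-1H-indene-7-carboxylate | C=C(C=O)C[C@H]1C(=O)C=C2[C@@H](OC(=O)/C=C/C(C)=C/[C@H](C)CC)CC[C@@H](C(=O)OC(C)(C)C)[C@@]21C | intermediate
18 | (1R,4S,7R,7aS)-4-{[(2E,4E,6R)-4,6-dimethylocta-2,4-dienoyl]oxy}-1-(2-formylprop-2-en-1-yl)-7a-methyl-2-oxo-2,4,5,6,7,7a-hexahydro-1H-indene-7-carboxylic acid | C=C(C=O)C[C@H]1C(=O)C=C2[C@@H](OC(=O)/C=C/C(C)=C/[C@H](C)CC)CC[C@@H](C(=O)O)[C@@]21C | target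

**Step count and risks**

Total step count: 12. Longest linear sequence: 10 steps (steps 1 to 8, then 11 and 12); steps 9 and 10 make the side-chain acid.

Most likely to fail:

Step 2. The alkene is tetrasubstituted, so rate and enantioselectivity of the hydrogenation are uncertain. The fallback sets out from 3: hydrogenation over Pd/C (H2, EtOAc) gives rac-cis-2-methyl-3-oxocyclohexane-1-carboxylic acid F1. This is resolved by crystallising 1-phenylethylammonium (1R,2R)-2-methyl-3-oxocyclohexane-1-carboxylate F2 (using the amine enantiomer that makes this salt the less soluble one). Dilute HCl frees the acid and the route is rejoined at 4.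

Step 4. Enolisation may go to the less substituted side, and the tetrasubstituted enolate may O-alkylate. The fallback sets out from 3: the imidate of step 3 gives tert-butyl 2-methyl-3-oxocyclohex-1-ene-1-carboxylate F3. Copper hydride 1,4-reduction (Cu(OAc)2, (R)-DTBM-SEGPHOS, (EtO)2MeSiH, toluene) sets C1 and gives the regiodefined silyl enol ether tert-butyl (1R)-3-{[diethoxy(methyl)silyl]oxy}-2-methylcyclohex-2-ene-1-carboxylate F4. MeLi then propargyl bromide alkylate C2 anti to the ester, and the route is rejoined at 6 (steps 2 and 3 are then not needed).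

Step 7. The dienol ether may form toward C1 instead of C4, the peracid may attack the alpha carbon, or the wrong face may react.

**Further compounds**

F1 | step 2 | rac-cis-2-methyl-3-oxocyclohexane-1-carboxylic acid | O=C1CCC[C@@H](C(=O)O)[C@H]1C.O=C1CCC[C@H](C(=O)O)[C@@H]1C
F2 | step 2 | 1-phenylethylammonium (1R,2R)-2-methyl-3-oxocyclohexane-1-carboxylate (one amine enantiomer, its stereocentre left unspecified in the SMILES) | CC([NH3+])c1ccccc1.O=C1CCC[C@@H](C([O-])=O)[C@H]1C
F3 | step 4 | tert-butyl 2-methyl-3-oxocyclohex-1-ene-1-carboxylate | CC1=C(C(=O)OC(C)(C)C)CCCC1=O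
F4 | step 4 | tert-butyl (1R)-3-{[diethoxy(methyl)silyl]oxy}-2-methylcyclohex-2-ene-1-carboxylate | CC1=C(O[Si](C)(OCC)OCC)CCC[C@H]1C(=O)OC(C)(C)C
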